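**Reading time.** The south-east flask is to be read at 61 h, and I wanted to know how far along its own stall it would stand by then.

| flask | starting material | free catalyst | time |
|---|---|---|---|
| north | 250 mM | 5.00 mM |  |
| north-west | 100 mM | 5.00 mM |  |
| south | 750 mM | 5.00 mM |  |
| south-west | 250 mM | 15.0 mM |  |
| south-east | 120 mM | 1.70 mM | 61 h |

| run | time / h | [target] / mM |
|---|---|---|
| north run | 2.4 | 3 |
| north run | 4.2 | 6 |
| north run | 7.1 | 19 |
| north run | 12 | 22 |
| north run | 21 | 35 |
| north run | 36 | 51 |
| north run | 61 | 53 |
| north-west run | 2.4 | 0 |
| north-west run | 4.2 | 7 |
| north-west run | 7.1 | 12 |
| north-west run | 12 | 15 |
| north-west run | 21 | 23 |
| north-west run | 36 | 20 |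
| north-west run | 61 | 33 |
| south run | 2.4 | 10 |
| south run | 4.2 | 14 |
| south run | 7.1 | 36 |
| south run | 12 | 47 |
| south run | 21 | 59 |
| south run | 36 | 84 |
| south run | 61 | 74 |
| south-west run | 2.4 | 40 |
| south-west run | 4.2 | 62 |
| south-west run | 7.1 | 92 |
| south-west run | 12 | 123 |
| south-west run | 21 | 130 |
| south-west run | 36 | 130 |
| south-west run | 61 | 137 |

(standard deviation of a reading: 4 mM)

* reaction order in [free catalyst] at the outset, round the charge of the north run, defined at two percent of the starting material turned into target
* reaction order in [starting material] at the outset, round the charge of the north run, defined at two percent of the starting material turned into target (one fixed amount of target, the same in the runs compared)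
* target in the south-east run at 61 h, as a share of the starting material charged

- Overall: starting material -> target, with free catalyst as catalyst.
- Constant volume, constant temperature.
- Readings of a species count what is bound in complexes too.
- An order is taken over about fifteen percent of the charge, up and down.

**The stall.** The north run read 51 mM at 36 h and 53 mM at 61 h, a stall share of 21.2% of its charge. The turnover number, target per free catalyst charged, read 10.6 there and 9.13 in the south-west run, so I took the stall as proportional to the catalyst charge. The north-west share of 33.0% suggested a share falling as the root of the substrate charge. For the south-east flask this gave 10.4%.

**One number.** I guessed a rate proportional to starting material and to free catalyst squared, with free catalyst lost in proportion to itself and to target. With starting material frozen, this reproduces that stall, and the share of the stall reached is the hyperbolic tangent of one number. That number is the stall clock θ, elapsed time over the time the early rate would need to fill the stall, growing with catalyst charge and the root of substrate charge. The north reading at 21 h gave a clock time, the time in which θ reaches 1 in the north run, of 26.5 h, so I put the south-east flask at θ = 0.543. That is 49.5% of its stall, or 5.15% of its charge.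

**The test.** At 21 h the clock gave the north-west run 15.5%, but it read 23.0%. At 12 h it gave the south run 8.03%, but it read 6.27%. One number was not enough, and the two misses pointed one way: I kept the order of 2 in catalyst, put the order in substrate under 1, and, the south-east charge being smaller than the north charge, took my share as on the low side.

**The forecast.** The forecast gave an order of 1.9 in free catalyst, an order of 0.55 in starting material and a share of 5.5%, above my share, reasoning that "Death therefore looks second order in catalyst".

**The flask.** At 61 h the south-east flask held 6.03% of its charge as target, and round the charge of the north run the orders at the outset were 2.0 in free catalyst and 0.76 in starting material.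

    free catalyst + starting material ⇌ catalyst-substrate complex, settled at all times (0.6130 L mol⁻¹)
    catalyst-substrate complex + free catalyst → target + 2 free catalyst (741.6 L mol⁻¹ h⁻¹)
    free catalyst + target → spent catalyst + target (0.7956 L mol⁻¹ h⁻¹)

That share is 58.0% of my stall share, against the 49.5% the clock gave. In the south-west run, taking its read stall of 137 mM and scaling θ from the south-east flask, the clock put half of the charge at 13.6 h, and the flask reached it at 14.4 h.

(The numbers in the tables are calculated on assumed constants; scatter was added.)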